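The vessel is closed, stirred and isothermal, and from flask to flask we change the initiator.

in all of them: starting material 0.35 M; transfer agent 0.105 M; radical scavenger 1.7 mM

| flask | coupling partner | initiator | remark | time |
|---|---|---|---|---|
| summer | 0.63 M | 1.6 mM | run made earlier |  |
| winter | 0.63 M | 31 mM | run made earlier |  |
| larch | 0.630 M | 20 mM |  | 20 h |
| alder | 0.630 M | 25 mM |  | 20 h |
| cedar | 0.630 M | 12 mM |  | 20 h |
| maple | 0.630 M | 8.8 mM |  | 20 h |
| birch | 0.630 M | 40 mM |  | 20 h |
| oak | 0.630 M | 3.0 mM |  | 20 h |

| run | time / h | target / % | starting material / % |
|---|---|---|---|
| summer | 2.50 | 0 | 99.6 |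
| summer | 5.00 | 0.5 | 100.6 |
| summer | 8.00 | 0.9 | 100.7 |
| summer | 10.0 | 0 | 98.1 |
| winter | 0.833 | 0 | 96.9 |
| winter | 2.00 | 3.0 | 96.8 |
| winter | 4.00 | 8.1 | 92.7 |
| winter | 10.0 | 23.2 | 75.8 |

(each reading ± 1 percentage point)



- all flasks from highest to lowest amount of target, in percent of the starting material charged, at 20 h (larch / alder / cedar / maple / birch / oak)
- the amount of target, in percent of the starting material charged of the flask you put first, at 20 h
- the amount of target, in percent of the starting material charged of the flask you put last, at 20 h

The winter run makes target after a wait, an induction period, and the summer run, with far less initiator, shows nothing beyond the scatter by its last reading. We therefore read the wait as the time the radicals need to clear the radical scavenger, so that the wait multiplied by the initiator, taken as a fraction of the starting material charged, should be one figure for every flask. We begin with a straight line through the last two winter readings: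

    winter slope, as a fraction of the charge: 0.0252 h⁻¹
    wait on that line: 0.781 h
    wait times initiator fraction: 0.0692 h
    wait in oak: 8.08 h

The weak link is the straight line, since a run that spends its starting material bends, and a bent curve run back along a straight line gives too short a wait. We reforge it by letting the rate follow the fraction still unconverted:

    rate constant in winter: 0.0299 h⁻¹
    wait in winter: 1.18 h
    clearing dose: 0.104 h

This clearing dose, the wait times the initiator fraction, puts the summer wait at 22.8 h, later than its last reading, which agrees with summer readings that stay flat within their scatter. We then scale the rate constant with the square root of the initiator, which is an assumption of ours, and reckon the target after the wait: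

    birch: wait 0.912 h, target 47.7 %
    oak: wait 12.2 h, target 7.04 %

More initiator shortens the wait and raises the rate, so we rank the flasks by their initiator.

The forecast, made from the same two runs, gives birch > alder > larch > cedar > maple > oak, with 48 % (38 % to 57 %) first and 7 % (2 % to 12 %) last, and it grants that “The data don't test the square root”.

The flasks stand birch > alder > larch > cedar > maple > oak, with birch at 46.9 % and oak at 3.16 %.

    2 idle radical → ended radicals (k = 8.70 × 10⁶ M⁻¹ s⁻¹)
    second chain carrier + radical scavenger → ended chains B (k = 5.90 × 10⁵ M⁻¹ s⁻¹)
    2 second chain carrier → ended chains A (k = 1.20 × 10⁸ M⁻¹ s⁻¹)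
    initiator → 2 initiating radical (k = 0.0210 h⁻¹)
    starting material + initiating radical → capped initiator + first chain carrier (k = 13000 M⁻¹ s⁻¹)
    starting material + second chain carrier → released group + first chain carrier (k = 7.40 × 10⁵ M⁻¹ h⁻¹)
    transfer agent + first chain carrier → side product + idle radical (kL = 1.80 × 10⁵ M⁻¹ h⁻¹)
    coupling partner + first chain carrier → target + second chain carrier (k = 3.00 × 10⁶ M⁻¹ h⁻¹)

The clearing dose gives birch a wait of 0.912 h out of 20 h, and yet birch holds 46.9 %: the second chain carriers ending on one another and the time given act together here, for birch gives 98.6 % without that ending step and 96.8 % at 200 h. On maple the dose gives a wait of 4.14 h and a target of 22.3 %, and the flask holds 18.5 %.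

All runs are simulated from invented constants; noise was put on by code.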